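The target, (2S)-5,7-dimethoxy-2-(4-methoxyphenyl)-6-prenylchroman, is cut across ring C at C2–C3 and C4–C4a. The route exploits that C3 and C4 carry only hydrogen and form an unsubstituted CH2–CH2 link between C2 (bound to O1 and the 4-methoxyphenyl ring) and C4a of ring A, so an O-aryl oxocarbenium ion (O1=C2) can take up a two-carbon alkene in a cationic [4+2] annulation. Phenyl vinyl sulfide is that alkene: under a chiral confined Brønsted acid one operation forms both bonds, closes ring C and sets C2, leaving a removable phenylthio group on C4. The precursor is the racemic mixed acetal of 4-methoxybenzaldehyde bearing one methoxy and one 3,5-dimethoxy-4-prenylphenoxy group.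

Key step: step 6

Remark: which antipode of the chiral acid leads to the 2S series cannot be predicted, so the route is written for the antipode that does; both are accessible from (R)- or (S)-BINOL.

Step 1
Reactants: 1 3,5-dimethoxyphenol
Product: 2 (3,5-dimethoxyphenoxy)triisopropylsilane
Conditions: TIPSCl, imidazole, DMF, 0 °C to rt
Reagents that add atoms: chlorotriisopropylsilane (TIPSCl), CC(C)[Si](Cl)(C(C)C)C(C)C
Why: Silyl ether formation at the phenol with imidazole as base and activator; the bulky triisopropylsilyl group removes the acidic OH, resists n-BuLi and shields its two ortho positions.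

Step 2
Reactants: 2 (3,5-dimethoxyphenoxy)triisopropylsilane; 3 prenyl bromide (1-bromo-3-methylbut-2-ene)
Product: 5 [3,5-dimethoxy-4-(3-methylbut-2-enyl)phenoxy]triisopropylsilane, via aryllithium 4 (not isolated)
Conditions: n-BuLi, THF, 0 °C to rt; then 3, −78 °C to rt
Reagents that add atoms: none
Why: Directed ortho-lithiation at the C–H flanked by two coordinating methoxy groups (the positions next to the bulky, poorly coordinating silyloxy group are disfavoured), followed by SN2 alkylation of the aryllithium at the primary carbon of the allylic bromide.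

Step 3
Reactants: 5 [3,5-dimethoxy-4-(3-methylbut-2-enyl)phenoxy]triisopropylsilane
Product: 6 3,5-dimethoxy-4-(3-methylbut-2-enyl)phenol
Conditions: TBAF, AcOH, THF, 0 °C to rt
Reagents that add atoms: none
Why: Fluoride-induced desilylation of an aryl silyl ether, driven by the Si–F bond; the buffered conditions leave the methyl ethers and the alkene untouched.

Step 4
Reactants: 7 4-methoxybenzaldehyde dimethyl acetal
Product: 8 rac-1-[chloro(methoxy)methyl]-4-methoxybenzene (crude, used at once)
Conditions: AcCl, SOCl2 (cat.), neat, 0 °C to rt; volatiles removed in vacuo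
Reagents that add atoms: acetyl chloride, CC(=O)Cl
Why: Acetal to α-chloro ether exchange: O-acylation of one methoxy group, loss of methyl acetate and capture of the aryl-stabilised oxocarbenium ion by chloride.

Step 5
Reactants: 6 3,5-dimethoxy-4-(3-methylbut-2-enyl)phenol; 8 rac-1-[chloro(methoxy)methyl]-4-methoxybenzene
Product: 10 rac-1,3-dimethoxy-5-[methoxy(4-methoxyphenyl)methoxy]-2-(3-methylbut-2-enyl)benzene (mixed O-aryl O-methyl acetal), via sodium phenoxide 9 (not isolated)
Conditions: NaH, THF/DMF, 0 °C; then crude 8, 0 °C to rt; aq. NaHCO3 work-up, Et3N-treated silica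
Reagents that add atoms: none
Why: Williamson-type O-alkylation of the sodium phenoxide by the highly reactive α-chloro ether in a polar aprotic medium, the standard entry to mixed aryl methyl acetals; the new acetal centre is racemic and is erased in step 6.

Step 6
Reactants: 10 rac-1,3-dimethoxy-5-[methoxy(4-methoxyphenyl)methoxy]-2-(3-methylbut-2-enyl)benzene; 11 phenyl vinyl sulfide
Product: 14 (2S,4S)-5,7-dimethoxy-2-(4-methoxyphenyl)-4-(phenylthio)-6-(3-methylbut-2-enyl)chroman (2,4-cis), via O-aryl oxocarbenium ion 12 (not isolated), via thionium ion 13 (not isolated)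
Conditions: 11 (3 equiv), chiral IDPi acid (BINOL-derived imidodiphosphorimidate with 3,5-bis(trifluoromethyl)phenyl groups at the four 3,3'-positions and two P=N–SO2CF3 groups, 5 mol %), 5 Å molecular sieves, toluene, −60 °C, slow addition of 10; Et3N quench
Reagents that add atoms: none
Why: Proposed new method: the acid protonates the methoxy oxygen of 10, methanol leaves and is held by the sieves, and the (E)-O-aryl oxocarbenium ion 12, paired with the confined chiral anion, is attacked at C2 by the CH2 carbon of 11 to give thionium ion 13, which an ortho carbon of ring A captures before the arenium proton returns to the anion and turns the catalyst over. The closest known reaction types are the SnCl4-promoted racemic oxa-Povarov annulation of aryl oxocarbenium ions with alkenes and chiral-counteranion-directed additions of π-nucleophiles to oxocarbenium ions; joining them in a catalytic enantioselective annulation is the untested part. Ring C closes by a 6-exo-trig Friedel–Crafts attack of the arene on the thionium carbon, the second bond of a stepwise cationic [4+2] process. C2 is set in the first C–C bond formation, where the chiral anion shields one face of the planar oxocarbenium ion; C4 follows from a chair-like closure with the 4-methoxyphenyl and phenylthio groups pseudo-equatorial (2,4-cis) and does not matter in the end because step 7 turns it into CH2. The step needs loss of methanol and not of phenol 6 (the alkyl-type oxygen is the stronger base and methanol is trapped irreversibly while phenol loss is reversible), attack by 11 and not by the prenyl alkene or a second arene (the vinyl sulfide is the better π-nucleophile and is kept in excess while 10 is added slowly), and a single site of ring closure (the two ortho carbons of ring A are equivalent and each is activated by O1 and by an ortho and a para methoxy group).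

Step 7
Reactants: 14 (2S,4S)-5,7-dimethoxy-2-(4-methoxyphenyl)-4-(phenylthio)-6-(3-methylbut-2-enyl)chroman
Product: 16 (2S)-5,7-dimethoxy-2-(4-methoxyphenyl)-6-(3-methylbut-2-enyl)chroman, via C4 benzylic radical 15 (not isolated)
Conditions: Bu3SnH (3 equiv), AIBN (azobisisobutyronitrile, cat., in portions), degassed toluene, 100 °C
Reagents that add atoms: none
Why: Radical chain desulfurization: the tributyltin radical abstracts the phenylthio group to give the C4 benzylic radical stabilised by electron-rich ring A, which takes hydrogen from Bu3SnH; the trisubstituted prenyl alkene and C2 are not involved, so the 2S centre is kept.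

Compound list
1 | 3,5-dimethoxyphenol | COc1cc(O)cc(OC)c1 | starting material
2 | (3,5-dimethoxyphenoxy)triisopropylsilane | COc1cc(O[Si](C(C)C)(C(C)C)C(C)C)cc(OC)c1 | intermediate
3 | prenyl bromide (1-bromo-3-methylbut-2-ene) | CC(C)=CCBr | starting material
4 | [2,6-dimethoxy-4-(triisopropylsilyloxy)phenyl]lithium (not isolated) | [Li]c1c(OC)cc(O[Si](C(C)C)(C(C)C)C(C)C)cc1OC | intermediate
5 | [3,5-dimethoxy-4-(3-methylbut-2-enyl)phenoxy]triisopropylsilane | COc1cc(O[Si](C(C)C)(C(C)C)C(C)C)cc(OC)c1CC=C(C)C | intermediate
6 | 3,5-dimethoxy-4-(3-methylbut-2-enyl)phenol | COc1cc(O)cc(OC)c1CC=C(C)C | intermediate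
7 | 4-methoxybenzaldehyde dimethyl acetal | COc1ccc(C(OC)OC)cc1 | starting material
8 | rac-1-[chloro(methoxy)methyl]-4-methoxybenzene | COc1ccc(C(Cl)OC)cc1 | intermediate
9 | sodium 3,5-dimethoxy-4-(3-methylbut-2-enyl)phenoxide (not isolated) | [Na+].[O-]c1cc(OC)c(CC=C(C)C)c(OC)c1 | intermediate
10 | rac-1,3-dimethoxy-5-[methoxy(4-methoxyphenyl)methoxy]-2-(3-methylbut-2-enyl)benzene | COc1ccc(C(OC)Oc2cc(OC)c(CC=C(C)C)c(OC)c2)cc1 | intermediate
11 | phenyl vinyl sulfide | C=CSc1ccccc1 | starting material
12 | (E)-[3,5-dimethoxy-4-(3-methylbut-2-enyl)phenyl](4-methoxybenzylidene)oxonium, paired with the chiral anion (not isolated) | COc1ccc(/C=[O+]/c2cc(OC)c(CC=C(C)C)c(OC)c2)cc1 | intermediate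
13 | (S)-{3-[3,5-dimethoxy-4-(3-methylbut-2-enyl)phenoxy]-3-(4-methoxyphenyl)propylidene}(phenyl)sulfonium (not isolated) | COc1ccc([C@H](CC=[S+]c2ccccc2)Oc2cc(OC)c(CC=C(C)C)c(OC)c2)cc1 | intermediate
14 | (2S,4S)-5,7-dimethoxy-2-(4-methoxyphenyl)-4-(phenylthio)-6-(3-methylbut-2-enyl)chroman (2,4-cis) | COc1ccc([C@@H]2C[C@H](Sc3ccccc3)c4c(cc(OC)c(CC=C(C)C)c4OC)O2)cc1 | intermediate
15 | (2S)-5,7-dimethoxy-2-(4-methoxyphenyl)-6-(3-methylbut-2-enyl)chroman-4-yl radical (not isolated) | COc1ccc([C@@H]2C[CH]c3c(cc(OC)c(CC=C(C)C)c3OC)O2)cc1 | intermediate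
16 | (2S)-5,7-dimethoxy-2-(4-methoxyphenyl)-6-(3-methylbut-2-enyl)chroman | COc1ccc([C@@H]2CCc3c(cc(OC)c(CC=C(C)C)c3OC)O2)cc1 | target

Total step count: 7. Longest linear sequence: 6 steps (steps 1, 2, 3, 5, 6, 7); step 4 is a one-step branch.

Steps most likely to fail

Step 6. The chiral anion may discriminate poorly between the faces of the oxocarbenium ion, the acetal may ionize at the aryloxy oxygen, or turnover may stall if methanol is not removed. The fallback sets out from 10 and 11 and uses the known stoichiometric Lewis-acid form of the annulation (SnCl4, CH2Cl2, −78 °C), which should give racemic 5,7-dimethoxy-2-(4-methoxyphenyl)-4-(phenylthio)-6-(3-methylbut-2-enyl)chroman F1, whose C4 configuration is immaterial. Reduction under the conditions of step 7 should give racemic 5,7-dimethoxy-2-(4-methoxyphenyl)-6-(3-methylbut-2-enyl)chroman F2. Preparative HPLC on a cellulose tris(3,5-dimethylphenylcarbamate) phase would then separate F2 into the target and its (2R)-enantiomer F3. The fallback comes back to the route at 16.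

Step 5. The ambident, very electron-rich phenoxide may be alkylated at an ortho carbon instead of oxygen, or the chloro ether may be lost to moisture before capture. The fallback sets out from 6 and 7 and avoids the chloride: 7 is treated with TESOTf and 2,4,6-collidine (CH2Cl2, 0 °C) to form 1-[methoxy(4-methoxyphenyl)methyl]-2,4,6-trimethylpyridinium triflate F4, which is not isolated. Phenol 6 then displaces collidine under weakly basic conditions, a known way to make mixed acetals from dimethyl acetals and hydroxy compounds. The fallback comes back to the route at 10.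

Step 2. Metalation may occur next to the silyloxy group, with migration of silicon from oxygen to carbon, instead of between the methoxy groups. The fallback sets out from 3 and needs no silyl ether. Commercial 1,3-dimethoxybenzene (COc1cccc(OC)c1) is lithiated at C2 (n-BuLi, THF, 0 °C) to 2,6-dimethoxyphenyllithium F5 and alkylated with 3 to 1,3-dimethoxy-2-(3-methylbut-2-enyl)benzene F6. Sterically controlled C–H borylation ([Ir(OMe)(cod)]2, 4,4'-di-tert-butyl-2,2'-bipyridine, B2pin2, THF, 60 °C) at the only C–H without an ortho substituent should give 2-[3,5-dimethoxy-4-(3-methylbut-2-enyl)phenyl]-4,4,5,5-tetramethyl-1,3,2-dioxaborolane F7. Oxidation (aq. H2O2, NaOH, THF, 0 °C) then gives the phenol, and the fallback comes back to the route at 6.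

Further compounds
F1 | step 6 | rac-5,7-dimethoxy-2-(4-methoxyphenyl)-4-(phenylthio)-6-(3-methylbut-2-enyl)chroman | COc1ccc(C2CC(Sc3ccccc3)c3c(cc(OC)c(CC=C(C)C)c3OC)O2)cc1
F2 | step 6 | rac-5,7-dimethoxy-2-(4-methoxyphenyl)-6-(3-methylbut-2-enyl)chroman | COc1ccc(C2CCc3c(cc(OC)c(CC=C(C)C)c3OC)O2)cc1
F3 | step 6 | (2R)-5,7-dimethoxy-2-(4-methoxyphenyl)-6-(3-methylbut-2-enyl)chroman | COc1ccc([C@H]2CCc3c(cc(OC)c(CC=C(C)C)c3OC)O2)cc1
F4 | step 5 | 1-[methoxy(4-methoxyphenyl)methyl]-2,4,6-trimethylpyridinium triflate (racemic, not isolated) | COc1ccc(C(OC)[n+]2c(C)cc(C)cc2C)cc1.[O-]S(=O)(=O)C(F)(F)F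
F5 | step 2 | 2,6-dimethoxyphenyllithium (not isolated) | [Li]c1c(OC)cccc1OC
F6 | step 2 | 1,3-dimethoxy-2-(3-methylbut-2-enyl)benzene | COc1cccc(OC)c1CC=C(C)C
F7 | step 2 | 2-[3,5-dimethoxy-4-(3-methylbut-2-enyl)phenyl]-4,4,5,5-tetramethyl-1,3,2-dioxaborolane | COc1cc(B2OC(C)(C)C(C)(C)O2)cc(OC)c1CC=C(C)C
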